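## Analysis of the target

CNP0175889.7 (35) is a ten-membered carbocycle, cis-fused at C6–C7 to an α-methylene-γ-butyrolactone. The numbering used throughout is: ring carbons C1–C10; lactone carbons C11 and C12 (carbonyl) with the exocyclic methylene C13 and the ring oxygen on C6; C14 is the methylene on C10 and C15 the methyl on C4. The ring also carries a Z trisubstituted C4=C5 olefin, free carbinols at C1 and C3, and an angelate on O8. There are five stereocentres, 1R, 3S, 6S, 7R and 8R. The C1 and C3 hydroxyls are syn. In the C6–C7–C8 triad the C11 branch on C7 is anti to both flanking oxygens, so that O6 and O8 are 1,3-syn and H6 and H7 are cis. The methylene lactone is a Michael acceptor and a dipolarophile, the angelate isomerises to the tiglate under base or nucleophiles, and both carbinols are allylic. The difficulties are the closure of a ten-membered ring that contains a Z trisubstituted olefin, the distinction of O6 from O8 (either can lactonise onto C12), and the absence of any direct relay between the C1/C3 pair and the C6–C8 triad. The strategy rests on the segment C1(OH)–C2H2–C3(OH), which lies between the C10=C14 and C4=C5 olefins. It is a reduced β-hydroxy ketone, hence an isoxazoline formed from a nitrile oxide at C1 and a terminal C2=C3 olefin, and making it can also close the ring.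

## Retrosynthetic reasoning

35 back to 34, then 31 and 32. The O8–acyl bond and the acetal C–O bonds are cut first, because the Z enoate of the angelate would not survive enolate, hydride or dipole chemistry. The diol must stay masked while the lactone is enolised and O8 is acylated. The forward steps must esterify a hindered secondary alcohol with 32 without Z to E isomerisation, and then hydrolyse the acetal of 34 under acid mild enough for two allylic alcohols.

31 back to 30, 28 and 27. The C11=C13 bond is removed. An α-methylene lactone would compete as a dipolarophile in the ring closure and as a hydride and Michael acceptor afterwards, so it is installed on the finished carbocycle from the lactone enolate of 27. Nothing β to that enolate can be eliminated.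

27 back to 26 and 24. The C1–H bond is cut, so the C1 carbinol comes from a ketone. The free C3 hydroxyl of 24 can deliver hydride through a boron chelate, so one stereocentre sets the other, and no independent control of C1 is needed.

24 back to 22. The C1 carbonyl and the C3 hydroxyl are joined again through nitrogen as an N–O bridge. The β-hydroxy ketone is thus carried as an isoxazoline, which is inert to everything before it and is cut reductively in one step.

22 back to 21 and 20. This is the key disconnection: C1–C2 and O–C3 are cut together. It is made here and not at a lactone or olefin bond because it removes a ring bond and the C3 oxygen in one step. It also leaves a precursor, 20, whose three stereocentres all sit on a simple γ-lactone. The forward reaction has to close a ten-membered ring in the bridged mode faster than the dipole 21 dimerises, and it must add to one face of the vinyl group.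

20 back to 19, 18, 17 and 16. These are adjustments of the C1 oxidation level and of protecting groups only. C1 is carried as a 4-methoxybenzyl ether, which comes off without touching the silyl ether on O8.

16 back to 15. The C8–H bond is cut, not the C8–C9 bond. With C6 as the large substituent on C7, Felkin–Anh addition of an allyl metal to a C8 aldehyde would give the C8 epimer. Delivery of hydride to the same face of ketone 15 gives the required anti relation of O8 to C11.

15 back to 10 and 13. The C8–C9 bond is cut between an acyl donor and a 2-substituted allyl metal. This brings in C9, C10, C14 and C1 in one piece, with C1 already oxygenated.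

10 back to 9, then 6 and 3. The C6–C7 bond and the O6–C12 bond are cut. The anti relation of O6 to C11 is that of an anti aldol between a succinate enolate and the C6 aldehyde. Lactonisation of the aldol hydroxyl onto the distal ester gives the cis lactone and at the same time removes any later competition between O6 and O8 for C12.

6 back to 4 and 5; 3 back to 2 and 1; 13 back to 12 and 11. The auxiliary 4 is N-acylated with 5. The Z C4=C5 olefin is bought with 1, whose alkyne becomes the terminal vinyl group. The allyl bromide 13 comes from the symmetrical diol 11.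

## Alternatives that were turned down

Alternative 1: The C2–C3 bond is cut and C5 is joined to C10, which contracts the ten-membered ring to a cyclohexane carbinol. Forward, an anionic oxy-Cope rearrangement (KN(SiMe3)2, 18-crown-6) of the tertiary alkoxide would expand the six-membered ring. The C1–C10 enolate would be oxidised in the same flask to give the hydroxy ketone A1.
- For it: the ring is formed by a unimolecular sigmatropic shift that needs no dilution, and the cyclohexane template makes the stereocentres at C6–C8 easy to set. On the certainty of ring formation it is stronger than the chosen route.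
- Against it: A1 has its carbonyl at C10 and its hydroxyl at C1, so C10 must still be methylenated next to a free or protected carbinol in a medium ring.
- The C1 configuration comes from an enolate oxidation under macrocyclic control only.
- The Z geometry at C4=C5 and the C3 configuration both depend on the geometry of a trisubstituted silyl enol ether and on a boat or chair preference that cannot be enforced.
- O6 and O8 are both 4-methoxybenzyl ethers in A1, so the choice between them for lactonisation is still open.
- The lactone, its methylene and the angelate all remain to be built.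
- In its place the chosen route offers a shorter sequence after ring closure, a C1/C3 relation that is relayed and not set twice, and O6/O8 differentiation from the first stereo-defining step.

Alternative 2: The C6–C7 and C8–C9 bonds are cut together after joining C6 to C9, which leads back to an eight-membered dienone enol ester. Forward, irradiation would add the tethered silyl enol ether across the C6=C9 enone bond to give the tricyclic photoadduct A2. Scission of the C6–C9 cyclobutane bond would then unfold the ten-membered ring.
- For it: two ring bonds, the γ-lactone and the C7 and C8 stereocentres are made in one step, an eight-membered ring is easier to reach than a ten-membered one, and the expansion is driven by release of cyclobutane strain. In bonds formed per step it is stronger than the chosen route.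
- Against it: C6 is quaternary in A2. It must be returned to a methine by reductive cleavage next to the C10 ketone, with its configuration set at that late point and without allylic transposition of C4=C5.
- The regiochemistry of the [2+2] addition and its facial selectivity depend on remote C1 and C3 substituents of a flexible eight-membered dienone. That dienone can also isomerise at its olefins under irradiation.
- A2 again carries the ketone at C10, so methylenation and the whole endgame remain.
- The chosen route sets C6, C7 and C8 by established acyclic methods before the risky step and leaves one selectivity question in it, not four.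

Alternative 3: The O6–C6 bond and the O3–C3 bond are cut together across a C3=C4–C5=C6 ring diene, leading back to a cyclodecadiene carboxylic acid. Forward, Pd(OAc)2 with benzoquinone, LiOAc and catalytic LiCl in acetic acid would add the C12 carboxylate to C6 and acetate to C3. Both would add anti to divalent palladium and therefore on the same face, to give A3.
- For it: the methylene lactone, the C3 oxygen and the Z olefin appear in one late step with the angelate already in place, and no lactone enolate chemistry is needed. On directness of the endgame it is clearly stronger than the chosen route.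
- Against it: the ten-membered ring must already exist with the diene, the acrylic acid, the angelate, the C10 methylene and the C1 stereocentre. The hard problem is therefore only moved, and C1 has no relay from C3.
- On a mobile medium ring, the site and face of carboxylate attack follow the ring conformation.
- Benzoquinone can undergo a Diels–Alder reaction with a ring diene that can become s-cis.
- The final removal of the C3 acetate must be selective against the angelate, the lactone and the Michael-sensitive methylene group.
- The chosen route offers instead a ring closure that creates the C3 oxygen and the ring together, a directed reduction for C1, and protecting groups that come off under neutral or mildly acidic conditions.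

Key step: step 14

Remarks on the chemistry:
- (2Z)-3-Methylpent-2-en-4-yn-1-ol (1), the Z C6 building block of vitamin A manufacture, is taken as commercially available.
- The sense of induction in step 4 is taken from the chelated-enolate model (aldehyde on the enolate face opposite the benzyl group).
- The C7 descriptor changes between 15, 16 and 17 and between 30 and 31 only because CIP priorities change. There is no inversion.

## Route

Step 1
Reactants: 1 (2Z)-3-methylpent-2-en-4-yn-1-ol
Product: 2 (2Z)-3-methylpenta-2,4-dien-1-ol
Conditions: H2 (1 atm), Pd/CaCO3 poisoned with Pb(OAc)2 (Lindlar catalyst), quinoline, EtOAc, 23 °C, stopped after one equivalent of H2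
Reagents that add atoms: none
Why: Lindlar semihydrogenation; the terminal alkyne is reduced much faster than the olefins and the existing Z trisubstituted olefin is not touched, so the Z diene is obtained with its geometry taken from 1.

Step 2
Reactants: 2 (2Z)-3-methylpenta-2,4-dien-1-ol
Product: 3 (2Z)-3-methylpenta-2,4-dienal
Conditions: MnO2, CH2Cl2, 23 °C; filtered and used as a solution
Reagents that add atoms: none
Why: Allylic alcohol oxidation with MnO2; the neutral heterogeneous oxidant should leave the Z enal geometry intact, and the volatile aldehyde is not concentrated to dryness.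

Step 3
Reactants: 4 (4R)-4-benzyl-1,3-oxazolidin-2-one; 5 methyl 4-chloro-4-oxobutanoate
Product: 6 methyl 4-[(4R)-4-benzyl-2-oxo-1,3-oxazolidin-3-yl]-4-oxobutanoate
Conditions: n-BuLi, THF, −78 °C; then 5, −78→0 °C
Reagents that add atoms: none
Why: N-Acylation of the lithiated oxazolidinone by the acid chloride; the methyl ester is far less electrophilic and is retained.

Step 4
Reactants: 6 methyl 4-[(4R)-4-benzyl-2-oxo-1,3-oxazolidin-3-yl]-4-oxobutanoate; 3 (2Z)-3-methylpenta-2,4-dienal
Product: 9 (4R)-4-benzyl-3-{[(2S,3S)-2-[(1Z)-2-methylbuta-1,3-dien-1-yl]-5-oxooxolan-3-yl]carbonyl}-1,3-oxazolidin-2-one, via trimethylsilyl aldolate 7 (not isolated), via hydroxy ester 8 (not isolated)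
Conditions: MgCl2 (0.2 equiv), Et3N, Me3SiCl, EtOAc, 23 °C; then PPTS, MeOH, 23 °C; then PhMe, 50 °C
Reagents that add atoms: none
Why: Evans magnesium-catalysed anti-aldol reaction (soft enolisation at the imide α-carbon only), then acid-catalysed desilylation and lactonisation; the magnesium-chelated Z-enolate of 6 is attacked on the face away from the benzyl group, which sets C7, and the boat-like transition state places the new C6 oxygen anti to C11, so that closure of this hydroxyl onto the methyl ester gives the cis lactone and removes the only hydroxyl that could later compete with O8 for C12.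

Step 5
Reactants: 9 (4R)-4-benzyl-3-{[(2S,3S)-2-[(1Z)-2-methylbuta-1,3-dien-1-yl]-5-oxooxolan-3-yl]carbonyl}-1,3-oxazolidin-2-one
Product: 10 (2S,3S)-2-[(1Z)-2-methylbuta-1,3-dien-1-yl]-5-oxooxolane-3-carboxylic acid
Conditions: LiOH, H2O2, THF/H2O, 0 °C; then Na2SO3; then HCl to pH 2
Reagents that add atoms: hydrogen peroxide, OO
Why: Hydroperoxide cleavage of the N-acyl oxazolidinone at the exocyclic carbonyl; the weakly basic hydroperoxide should not epimerise C7, any lactone opened in the basic medium recloses on acidification (only the γ-lactone to C12 is possible), and 4 is recovered.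

Step 6
Reactants: 11 2-methylidenepropane-1,3-diol
Product: 12 2-{[(4-methoxybenzyl)oxy]methyl}prop-2-en-1-ol
Conditions: NaH (1 equiv), 4-MeOC6H4CH2Cl, Bu4NI (cat.), THF/DMF, 0→23 °C
Reagents that add atoms: 4-methoxybenzyl chloride, COc1ccc(CCl)cc1
Why: Williamson monoetherification of a symmetrical diol through its monoalkoxide; the bis-ether and unchanged diol are separated.

Step 7
Reactants: 12 2-{[(4-methoxybenzyl)oxy]methyl}prop-2-en-1-ol
Product: 13 1-({[2-(bromomethyl)prop-2-en-1-yl]oxy}methyl)-4-methoxybenzene
Conditions: CBr4, PPh3, CH2Cl2, 0 °C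
Reagents that add atoms: carbon tetrabromide, BrC(Br)(Br)Br
Why: Appel bromination of a primary allylic alcohol under neutral conditions that the benzylic ether tolerates.

Step 8
Reactants: 10 (2S,3S)-2-[(1Z)-2-methylbuta-1,3-dien-1-yl]-5-oxooxolane-3-carboxylic acid; 13 1-({[2-(bromomethyl)prop-2-en-1-yl]oxy}methyl)-4-methoxybenzene
Product: 15 (4S,5S)-4-(3-{[(4-methoxybenzyl)oxy]methyl}but-3-enoyl)-5-[(1Z)-2-methylbuta-1,3-dien-1-yl]oxolan-2-one, via acyl imidazole 14 (not isolated)
Conditions: carbonyldiimidazole, THF, 23 °C; then 13, In powder, THF/DMF, 0→23 °C; neutral work-up, used directly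
Reagents that add atoms: none
Why: Barbier-type acylation of an allylindium reagent by an acyl imidazole, a known route to β,γ-unsaturated ketones in which the tetrahedral adduct survives until work-up and prevents a second addition; allylindium does not attack the lactone, and the near-neutral medium is chosen to protect the cis C7 centre and the unconjugated olefin of the product.

Step 9
Reactants: 15 (4S,5S)-4-(3-{[(4-methoxybenzyl)oxy]methyl}but-3-enoyl)-5-[(1Z)-2-methylbuta-1,3-dien-1-yl]oxolan-2-one
Product: 16 (4R,5S)-4-[(1R)-1-hydroxy-3-{[(4-methoxybenzyl)oxy]methyl}but-3-en-1-yl]-5-[(1Z)-2-methylbuta-1,3-dien-1-yl]oxolan-2-one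
Conditions: LiBH(s-Bu)3 (L-Selectride), THF, −78 °C; AcOH quench at −78 °C
Reagents that add atoms: none
Why: Felkin–Anh-controlled ketone reduction; with C6 (branched and carrying the cis dienyl group) as the large substituent on C7 held anti to the incoming hydride, the bulky borohydride passes the C7 hydrogen and should give the 8R alcohol with O8 anti to C11, whereas allyl addition to the corresponding aldehyde would give the epimer; the cold acidic quench keeps the alkoxide from attacking the lactone carbonyl.

Step 10
Reactants: 16 (4R,5S)-4-[(1R)-1-hydroxy-3-{[(4-methoxybenzyl)oxy]methyl}but-3-en-1-yl]-5-[(1Z)-2-methylbuta-1,3-dien-1-yl]oxolan-2-one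
Product: 17 (4S,5S)-4-[(1R)-1-{[tert-butyl(dimethyl)silyl]oxy}-3-{[(4-methoxybenzyl)oxy]methyl}but-3-en-1-yl]-5-[(1Z)-2-methylbuta-1,3-dien-1-yl]oxolan-2-one
Conditions: t-BuMe2SiOTf, 2,6-lutidine, CH2Cl2, −78→0 °C
Reagents that add atoms: tert-butyldimethylsilyl trifluoromethanesulfonate, CC(C)(C)[Si](C)(C)OS(=O)(=O)C(F)(F)F
Why: Silylation of a hindered secondary alcohol with the silyl triflate and a non-nucleophilic base; this fixes O8 as the non-lactone oxygen for the rest of the route.

Step 11
Reactants: 17 (4S,5S)-4-[(1R)-1-{[tert-butyl(dimethyl)silyl]oxy}-3-{[(4-methoxybenzyl)oxy]methyl}but-3-en-1-yl]-5-[(1Z)-2-methylbuta-1,3-dien-1-yl]oxolan-2-one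
Product: 18 (4S,5S)-4-[(1R)-1-{[tert-butyl(dimethyl)silyl]oxy}-3-(hydroxymethyl)but-3-en-1-yl]-5-[(1Z)-2-methylbuta-1,3-dien-1-yl]oxolan-2-one
Conditions: DDQ, CH2Cl2/pH 7 phosphate buffer, 0 °C
Reagents that add atoms: none
Why: Oxidative cleavage of the 4-methoxybenzyl ether by hydride abstraction and hydrolysis; the silyl ether and lactone are inert, and the Z-substituted diene cannot easily reach the s-cis form needed for a Diels–Alder reaction with the quinone.

Step 12
Reactants: 18 (4S,5S)-4-[(1R)-1-{[tert-butyl(dimethyl)silyl]oxy}-3-(hydroxymethyl)but-3-en-1-yl]-5-[(1Z)-2-methylbuta-1,3-dien-1-yl]oxolan-2-one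
Product: 19 (4S,5S)-4-[(1R)-1-{[tert-butyl(dimethyl)silyl]oxy}-3-formylbut-3-en-1-yl]-5-[(1Z)-2-methylbuta-1,3-dien-1-yl]oxolan-2-one
Conditions: MnO2, CH2Cl2, 23 °C
Reagents that add atoms: none
Why: Allylic oxidation with MnO2 to the 2-substituted acrolein; the neutral conditions avoid polymerisation or conjugate addition, and the enal is used at once.

Step 13
Reactants: 19 (4S,5S)-4-[(1R)-1-{[tert-butyl(dimethyl)silyl]oxy}-3-formylbut-3-en-1-yl]-5-[(1Z)-2-methylbuta-1,3-dien-1-yl]oxolan-2-one
Product: 20 (4S,5S)-4-[(1R)-1-{[tert-butyl(dimethyl)silyl]oxy}-3-[(E)-(hydroxyimino)methyl]but-3-en-1-yl]-5-[(1Z)-2-methylbuta-1,3-dien-1-yl]oxolan-2-one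
Conditions: NH2OH·HCl, NaOAc, EtOH/THF, 0→23 °C
Reagents that add atoms: hydroxylamine hydrochloride, Cl.NO
Why: Oxime condensation; with acetate buffer, 1,2-addition to the aldehyde is faster than conjugate addition to the 2-methylene unit, and the E aldoxime is the usual product.

Step 14
Reactants: 20 (4S,5S)-4-[(1R)-1-{[tert-butyl(dimethyl)silyl]oxy}-3-[(E)-(hydroxyimino)methyl]but-3-en-1-yl]-5-[(1Z)-2-methylbuta-1,3-dien-1-yl]oxolan-2-one
Product: 22 isoxazoline-bridged lactone: ten-membered carbocycle C1–C10 with 4Z olefin, C10=C14 methylene, cis 12,6-lactone (C11H2), 8-silyl ether and a 2-isoxazoline made of C1(=N)–C2–C3–O; 3S,6S,7S,8R, via nitrile oxide 21 (not isolated)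
Conditions: aqueous NaOCl added slowly, CH2Cl2, 0→23 °C, about 1 mM in 20
Reagents that add atoms: none
Why: Hypochlorite converts the aldoxime into nitrile oxide 21, which adds to the terminal C2=C3 olefin in a concerted, thermally allowed [3+2] cycloaddition; the closest known reaction type is the intramolecular nitrile oxide–olefin cycloaddition that closes macrocyclic carbocycles in the bridged mode, used here at its smallest practical ring size. The ten-membered carbocycle closes in the endo sense, the dipole carbon C1 bonding to the distal olefin carbon C2 so that both olefin carbons lie in the new ring, and the isoxazoline closes by O–C3 bonding, which leaves N–O as a two-atom bridge from C1 to C3 (a bicyclo[7.2.1] frame). This orientation is also the electronically normal one for a monosubstituted olefin (oxygen to the substituted carbon), so polarity and strain point the same way, whereas the fused mode would need a nine-membered ring and reversed regiochemistry. The only new stereocentre is C3 and it is controlled by C6: allylic 1,3-strain across the Z C4=C5 bond holds C6–H in the olefin plane towards C3, which puts C7 and the tether on one face of the diene and the lactone oxygen on the other, so the vinyl group, twisted out of conjugation, should be reached by the tethered dipole from the C7 side only, and this is expected to give the 3S configuration. Chemoselectivity for C2=C3 over the trisubstituted C4=C5 and the 1,1-disubstituted C10=C14 olefins follows from the higher dipolarophilicity of a terminal vinyl group and from the tether, which cannot bring C1 over either of the other two. The selectivity the step needs most is ring closure over dimerisation of 21 to a furoxan, which slow generation of the dipole at high dilution should secure. No base, metal or enolate is involved, so the lactone, the silyl ether and the 2-methylene unit conjugated to the dipole are left alone.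

Step 15
Reactants: 22 isoxazoline-bridged lactone (3S,6S,7S,8R)
Product: 24 (3S,6S,7S,8R)-3-hydroxy-1-oxo ten-membered lactone: C1 ketone conjugated to C10=C14, C3 carbinol, 4Z olefin, 8-silyl ether, cis 12,6-lactone (C11H2), via hydroxy imine 23 (not isolated)
Conditions: Mo(CO)6, MeCN/H2O (10:1), 80 °C
Reagents that add atoms: water, O
Why: Reductive N–O cleavage of a 2-isoxazoline by Mo(CO)6 and hydrolysis of the resulting β-hydroxy imine; unlike hydrogenolysis this leaves the three olefins alone, and C3 keeps the configuration set in step 14.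

Step 16
Reactants: 24 (3S,6S,7S,8R)-3-hydroxy-1-oxo ten-membered lactone
Product: 26 (1R,3S,6S,7S,8R)-1,3-diol: syn C1 and C3 carbinols, 4Z olefin, C10=C14 methylene, 8-silyl ether, cis 12,6-lactone (C11H2), via diethylborinate 25 (not isolated)
Conditions: Et2BOMe, THF/MeOH (4:1), −78 °C; NaBH4, −78 °C; AcOH quench; co-evaporation with MeOH
Reagents that add atoms: none
Why: Narasaka–Prasad reduction; the C3 borinate chelates the C1 carbonyl in a six-membered half-chair and external hydride adds axially to give the 1,3-syn diol (1R), while carbonyl activation by boron at −78 °C should favour 1,2- over 1,4-addition to the methylene ketone and leave the lactone untouched.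

Step 17
Reactants: 26 (1R,3S,6S,7S,8R)-1,3-diol
Product: 27 (1R,3S,6S,7S,8R)-1,3-O-isopropylidene acetal of 26
Conditions: Me2C(OMe)2, PPTS, CH2Cl2, 23 °C
Reagents that add atoms: 2,2-dimethoxypropane, COC(C)(C)OC
Why: Acetalisation by acetal exchange; a syn-1,3-diol gives a chair dioxane with both ring branches equatorial, and the mild acid spares the silyl ether and the allylic C–O bonds.

Step 18
Reactants: 27 (1R,3S,6S,7S,8R)-1,3-O-isopropylidene acetal
Product: 28 11-[(dimethylamino)methyl] lactone derived from 27 (configuration at C11 not defined, removed in step 19)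
Conditions: LiN(SiMe3)2, THF, −78 °C; then CH2=NMe2+ I−, −78→0 °C
Reagents that add atoms: N,N-dimethylmethylideneammonium iodide, C=[N+](C)C.[I-]
Why: Mannich reaction of the lactone lithium enolate with the preformed iminium salt; C11 is the only acidic position, and the enolate has no leaving group on its β-carbon C7.

Step 19
Reactants: 28 11-[(dimethylamino)methyl] lactone
Product: 30 (1R,3S,6S,7S,8R)-α-methylene lactone: C11=C13, 1,3-O-isopropylidene, 8-silyl ether, via ammonium iodide 29 (not isolated)
Conditions: MeI, CH2Cl2/MeOH, 23 °C; then aqueous NaHCO3, 23 °C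
Reagents that add atoms: none
Why: N-Methylation and base-induced β-elimination of trimethylamine (Hofmann-type, E1cB through the lactone enolate) gives the exocyclic enoate under conditions too mild to disturb C7.

Step 20
Reactants: 30 (1R,3S,6S,7S,8R)-α-methylene lactone silyl ether
Product: 31 (1R,3S,6S,7R,8R)-8-hydroxy α-methylene lactone with 1,3-O-isopropylidene
Conditions: HF·pyridine, pyridine, THF, 0→23 °C
Reagents that add atoms: none
Why: Fluoride-mediated desilylation under buffered, non-basic conditions, chosen over a basic fluoride source so that the freed O8 does not add to C12 or C13 and the acetal survives.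

Step 21
Reactants: 31 (1R,3S,6S,7R,8R)-8-hydroxy α-methylene lactone; 32 (2Z)-2-methylbut-2-enoic acid (angelic acid)
Product: 34 (1R,3S,6S,7R,8R)-8-O-angeloyl-1,3-O-isopropylidene derivative of the target, via mixed anhydride 33 (not isolated)
Conditions: 2,4,6-Cl3C6H2COCl, Et3N, PhMe, 23 °C; then 31, 75 °C
Reagents that add atoms: none
Why: Yamaguchi esterification through the 2,4,6-trichlorobenzoyl mixed anhydride, a standard way to acylate hindered alcohols with angelic acid while largely keeping the Z geometry, because no free nucleophilic catalyst adds reversibly to the enoate.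

Step 22
Reactants: 34 (1R,3S,6S,7R,8R)-8-O-angeloyl-1,3-O-isopropylidene derivative
Product: 35 CNP0175889.7, (1R,3S,6S,7R,8R,4Z)-1,3-dihydroxy-8-[(2Z)-2-methylbut-2-enoyloxy]germacra-4,10(14),11(13)-trien-12,6-olide
Conditions: AcOH/THF/H2O (3:1:1), 40 °C
Reagents that add atoms: none
Why: Acid-catalysed acetal hydrolysis; dilute acetic acid should release the diol without ionising the two allylic carbinols, isomerising the angelate or adding to the methylene lactone.

## Compound list

1 | (2Z)-3-methylpent-2-en-4-yn-1-ol | OC/C=C(/C)C#C | starting material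
2 | (2Z)-3-methylpenta-2,4-dien-1-ol | OC/C=C(/C)C=C | intermediate
3 | (2Z)-3-methylpenta-2,4-dienal | O=C/C=C(/C)C=C | intermediate
4 | (4R)-4-benzyl-1,3-oxazolidin-2-one | O=C1N[C@H](Cc2ccccc2)CO1 | starting material
5 | methyl 4-chloro-4-oxobutanoate | COC(=O)CCC(Cl)=O | starting material
6 | methyl 4-[(4R)-4-benzyl-2-oxo-1,3-oxazolidin-3-yl]-4-oxobutanoate | COC(=O)CCC(=O)N1[C@H](Cc2ccccc2)COC1=O | intermediate
7 | methyl (3S,4S,5Z)-3-{[(4R)-4-benzyl-2-oxo-1,3-oxazolidin-3-yl]carbonyl}-6-methyl-4-[(trimethylsilyl)oxy]octa-5,7-dienoate | COC(=O)C[C@H](C(=O)N1[C@H](Cc2ccccc2)COC1=O)[C@@H](O[Si](C)(C)C)/C=C(/C)C=C | intermediate (not isolated)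
8 | methyl (3S,4S,5Z)-3-{[(4R)-4-benzyl-2-oxo-1,3-oxazolidin-3-yl]carbonyl}-4-hydroxy-6-methylocta-5,7-dienoate | COC(=O)C[C@H](C(=O)N1[C@H](Cc2ccccc2)COC1=O)[C@@H](O)/C=C(/C)C=C | intermediate (not isolated)
9 | (4R)-4-benzyl-3-{[(2S,3S)-2-[(1Z)-2-methylbuta-1,3-dien-1-yl]-5-oxooxolan-3-yl]carbonyl}-1,3-oxazolidin-2-one | C1C(=O)O[C@@H](/C=C(/C)C=C)[C@H]1C(=O)N2[C@H](Cc3ccccc3)COC2=O | intermediate
10 | (2S,3S)-2-[(1Z)-2-methylbuta-1,3-dien-1-yl]-5-oxooxolane-3-carboxylic acid | C1C(=O)O[C@@H](/C=C(/C)C=C)[C@H]1C(=O)O | intermediate
11 | 2-methylidenepropane-1,3-diol | C=C(CO)CO | starting material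
12 | 2-{[(4-methoxybenzyl)oxy]methyl}prop-2-en-1-ol | C=C(CO)COCc1ccc(OC)cc1 | intermediate
13 | 1-({[2-(bromomethyl)prop-2-en-1-yl]oxy}methyl)-4-methoxybenzene | C=C(CBr)COCc1ccc(OC)cc1 | intermediate
14 | (4S,5S)-4-(1H-imidazol-1-ylcarbonyl)-5-[(1Z)-2-methylbuta-1,3-dien-1-yl]oxolan-2-one | C1C(=O)O[C@@H](/C=C(/C)C=C)[C@H]1C(=O)n1ccnc1 | intermediate (not isolated)
15 | (4S,5S)-4-(3-{[(4-methoxybenzyl)oxy]methyl}but-3-enoyl)-5-[(1Z)-2-methylbuta-1,3-dien-1-yl]oxolan-2-one | C1C(=O)O[C@@H](/C=C(/C)C=C)[C@H]1C(=O)CC(=C)COCc2ccc(OC)cc2 | intermediate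
16 | (4R,5S)-4-[(1R)-1-hydroxy-3-{[(4-methoxybenzyl)oxy]methyl}but-3-en-1-yl]-5-[(1Z)-2-methylbuta-1,3-dien-1-yl]oxolan-2-one | C1C(=O)O[C@@H](/C=C(/C)C=C)[C@H]1[C@H](O)CC(=C)COCc2ccc(OC)cc2 | intermediate
17 | (4S,5S)-4-[(1R)-1-{[tert-butyl(dimethyl)silyl]oxy}-3-{[(4-methoxybenzyl)oxy]methyl}but-3-en-1-yl]-5-[(1Z)-2-methylbuta-1,3-dien-1-yl]oxolan-2-one | C1C(=O)O[C@@H](/C=C(/C)C=C)[C@H]1[C@H](O[Si](C)(C)C(C)(C)C)CC(=C)COCc2ccc(OC)cc2 | intermediate
18 | (4S,5S)-4-[(1R)-1-{[tert-butyl(dimethyl)silyl]oxy}-3-(hydroxymethyl)but-3-en-1-yl]-5-[(1Z)-2-methylbuta-1,3-dien-1-yl]oxolan-2-one | C1C(=O)O[C@@H](/C=C(/C)C=C)[C@H]1[C@H](O[Si](C)(C)C(C)(C)C)CC(=C)CO | intermediate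
19 | (4S,5S)-4-[(1R)-1-{[tert-butyl(dimethyl)silyl]oxy}-3-formylbut-3-en-1-yl]-5-[(1Z)-2-methylbuta-1,3-dien-1-yl]oxolan-2-one | C1C(=O)O[C@@H](/C=C(/C)C=C)[C@H]1[C@H](O[Si](C)(C)C(C)(C)C)CC(=C)C=O | intermediate
20 | (4S,5S)-4-[(1R)-1-{[tert-butyl(dimethyl)silyl]oxy}-3-[(E)-(hydroxyimino)methyl]but-3-en-1-yl]-5-[(1Z)-2-methylbuta-1,3-dien-1-yl]oxolan-2-one (precursor of the key step) | C1C(=O)O[C@@H](/C=C(/C)C=C)[C@H]1[C@H](O[Si](C)(C)C(C)(C)C)CC(=C)/C=N/O | intermediate
21 | nitrile oxide of 20 (C1 as C≡N+–O−) | C1C(=O)O[C@@H](/C=C(/C)C=C)[C@H]1[C@H](O[Si](C)(C)C(C)(C)C)CC(=C)C#[N+][O-] | intermediate (not isolated)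
22 | (3S,6S,7S,8R)-isoxazoline-bridged ten-membered lactone: C1(=N)–C2–C3–O isoxazoline, 4Z olefin, C10=C14, 8-O-TBS, cis 12,6-lactone with C11H2 (product of the key step) | C1C(=O)O[C@H]2/C=C(/C)[C@@H]3CC(=NO3)C(=C)C[C@@H](O[Si](C)(C)C(C)(C)C)[C@@H]12 | intermediate
23 | (3S,6S,7S,8R)-3-hydroxy-1-imino ten-membered lactone | C1C(=O)O[C@H]2/C=C(/C)[C@@H](O)CC(=N)C(=C)C[C@@H](O[Si](C)(C)C(C)(C)C)[C@@H]12 | intermediate (not isolated)
24 | (3S,6S,7S,8R)-3-hydroxy-1-oxo ten-membered lactone, 8-O-TBS | C1C(=O)O[C@H]2/C=C(/C)[C@@H](O)CC(=O)C(=C)C[C@@H](O[Si](C)(C)C(C)(C)C)[C@@H]12 | intermediate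
25 | 3-O-diethylboryl derivative of 24 | C1C(=O)O[C@H]2/C=C(/C)[C@@H](OB(CC)CC)CC(=O)C(=C)C[C@@H](O[Si](C)(C)C(C)(C)C)[C@@H]12 | intermediate (not isolated)
26 | (1R,3S,6S,7S,8R)-1,3-dihydroxy ten-membered lactone, 8-O-TBS | C1C(=O)O[C@H]2/C=C(/C)[C@@H](O)C[C@@H](O)C(=C)C[C@@H](O[Si](C)(C)C(C)(C)C)[C@@H]12 | intermediate
27 | (1R,3S,6S,7S,8R)-1,3-O-isopropylidene acetal of 26 | C1C(=O)O[C@H]2/C=C(/C)[C@@H]3C[C@@H](OC(C)(C)O3)C(=C)C[C@@H](O[Si](C)(C)C(C)(C)C)[C@@H]12 | intermediate
28 | 11-[(dimethylamino)methyl] derivative of 27 (C11 undefined) | CN(C)CC1C(=O)O[C@H]2/C=C(/C)[C@@H]3C[C@@H](OC(C)(C)O3)C(=C)C[C@@H](O[Si](C)(C)C(C)(C)C)[C@@H]12 | intermediate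
29 | 11-[(trimethylammonio)methyl] iodide derived from 28 | C[N+](C)(C)CC1C(=O)O[C@H]2/C=C(/C)[C@@H]3C[C@@H](OC(C)(C)O3)C(=C)C[C@@H](O[Si](C)(C)C(C)(C)C)[C@@H]12.[I-] | intermediate (not isolated)
30 | (1R,3S,6S,7S,8R)-α-methylene lactone (C11=C13), 1,3-O-isopropylidene, 8-O-TBS | C=C1C(=O)O[C@H]2/C=C(/C)[C@@H]3C[C@@H](OC(C)(C)O3)C(=C)C[C@@H](O[Si](C)(C)C(C)(C)C)[C@@H]12 | intermediate
31 | (1R,3S,6S,7R,8R)-8-hydroxy α-methylene lactone, 1,3-O-isopropylidene | C=C1C(=O)O[C@H]2/C=C(/C)[C@@H]3C[C@@H](OC(C)(C)O3)C(=C)C[C@@H](O)[C@@H]12 | intermediate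
32 | (2Z)-2-methylbut-2-enoic acid (angelic acid) | C/C=C(/C)C(=O)O | starting material
33 | (2Z)-2-methylbut-2-enoic 2,4,6-trichlorobenzoic anhydride | C/C=C(/C)C(=O)OC(=O)c1c(Cl)cc(Cl)cc1Cl | intermediate (not isolated)
34 | (1R,3S,6S,7R,8R)-8-O-angeloyl-1,3-O-isopropylidene derivative of the target | C=C1C(=O)O[C@H]2/C=C(/C)[C@@H]3C[C@@H](OC(C)(C)O3)C(=C)C[C@@H](OC(=O)/C(C)=C\C)[C@@H]12 | intermediate
35 | CNP0175889.7, (1R,3S,6S,7R,8R,4Z)-1,3-dihydroxy-8-[(2Z)-2-methylbut-2-enoyloxy]germacra-4,10(14),11(13)-trien-12,6-olide | C=C1C(=O)O[C@H]2/C=C(/C)[C@@H](O)C[C@@H](O)C(=C)C[C@@H](OC(=O)/C(C)=C\C)[C@@H]12 | target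

## Step count and least certain steps

Total step count: 22. Longest linear sequence: 19 steps, from 1 to 35 (steps 1, 2, 4, 5 and 8 to 22). Steps 3, 6 and 7 prepare 6 and 13.

Step 14 (key step). The likeliest failure is that dimerisation or oligomerisation of the nitrile oxide outruns closure through a strained, bridged ten-membered transition state. A second failure is that the tether does not distinguish the two faces of the twisted vinyl group well enough, which would give the C3 epimer. The fallback replaces the nitrile oxide by a silyl nitronate, a dipole that does not dimerise and can be heated at high dilution (intramolecular silyl nitronate–olefin cycloaddition). It sets out from 18. Appel bromination (CBr4, PPh3) gives the allylic bromide F1, and displacement with NaNO2 (urea, DMF) gives the nitro compound F2. Me3SiCl and Et3N in toluene at high dilution, 23→80 °C, form the silyl nitronate F3, which cyclises with the same regiochemistry to the N-silyloxy isoxazolidine F4. p-Toluenesulfonic acid then eliminates silanol, and the route is rejoined at 22.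

Step 4. The 3,3-disubstituted dienal 3 is a weak acceptor, and during a slow addition it may lose its Z geometry or be silylated at the γ-methyl group under Et3N/Me3SiCl, with erosion of the anti selectivity. The fallback changes the acceptor and the order of events. It sets out from 1 and 6. MnO2 oxidation of 1 gives the enynal F5, which is more electrophilic and cannot equilibrate with a 2H-pyran. The same magnesium-catalysed aldol with 6 gives the silyl aldolate F6, acidic methanol gives the hydroxy ester F7, and lactonisation gives the alkynyl lactone imide F8. Semihydrogenation of the terminal alkyne of F8 (H2, Pd/CaCO3 poisoned with Pb(OAc)2, quinoline) rejoins the route at 9.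

Step 9. Hydride delivery to a ketone held next to a cis-substituted lactone may be poorly selective, or may prefer the face opposite to the one predicted. The fallback makes C8 in the C–C bond-forming event instead. It sets out from 10. Isobutyl chloroformate and N-methylmorpholine give the mixed carbonic anhydride F9, which NaBH4 reduces to the primary alcohol F10. Dess–Martin oxidation gives the aldehyde F11. Barbier allylation of F11 with 13 and In powder in THF/H2O rejoins the route at 16. Here the carbon nucleophile and the hydrogen have exchanged roles relative to step 9, so a substrate bias that disfavours 16 in the reduction favours it in the allylation.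

Step 21. The hindered O8 may acylate slowly, which leaves time for isomerisation of the activated angeloyl unit to the E (tigloyl) isomer and for migration of the lactone from O6 to the free O8 under the basic conditions. The fallback builds the Z olefin on the ester. It sets out from 31. Esterification with 2-[bis(2,2,2-trifluoroethoxy)phosphoryl]propanoic acid (dicyclohexylcarbodiimide, 4-dimethylaminopyridine) gives the phosphonate F12. Still–Gennari olefination of F12 with acetaldehyde (KN(SiMe3)2, 18-crown-6, THF, −78 °C) gives the Z enoate and rejoins the route at 34.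

## Further compounds

F1 | step 14 | (4S,5S)-4-[(1R)-3-(bromomethyl)-1-{[tert-butyl(dimethyl)silyl]oxy}but-3-en-1-yl]-5-[(1Z)-2-methylbuta-1,3-dien-1-yl]oxolan-2-one | C1C(=O)O[C@@H](/C=C(/C)C=C)[C@H]1[C@H](O[Si](C)(C)C(C)(C)C)CC(=C)CBr
F2 | step 14 | (4S,5S)-4-[(1R)-1-{[tert-butyl(dimethyl)silyl]oxy}-3-(nitromethyl)but-3-en-1-yl]-5-[(1Z)-2-methylbuta-1,3-dien-1-yl]oxolan-2-one | C1C(=O)O[C@@H](/C=C(/C)C=C)[C@H]1[C@H](O[Si](C)(C)C(C)(C)C)CC(=C)C[N+](=O)[O-]
F3 | step 14 | trimethylsilyl nitronate of F2 | C1C(=O)O[C@@H](/C=C(/C)C=C)[C@H]1[C@H](O[Si](C)(C)C(C)(C)C)CC(=C)C=[N+]([O-])O[Si](C)(C)C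
F4 | step 14 | N-(trimethylsilyloxy)isoxazolidine-bridged ten-membered lactone (C1 undefined) | C1C(=O)O[C@H]2/C=C(/C)[C@@H]3CC(N(O3)O[Si](C)(C)C)C(=C)C[C@@H](O[Si](C)(C)C(C)(C)C)[C@@H]12
F5 | step 4 | (2Z)-3-methylpent-2-en-4-ynal | O=C/C=C(/C)C#C
F6 | step 4 | methyl (3S,4S,5Z)-3-{[(4R)-4-benzyl-2-oxo-1,3-oxazolidin-3-yl]carbonyl}-6-methyl-4-[(trimethylsilyl)oxy]oct-5-en-7-ynoate | COC(=O)C[C@H](C(=O)N1[C@H](Cc2ccccc2)COC1=O)[C@@H](O[Si](C)(C)C)/C=C(/C)C#C
F7 | step 4 | methyl (3S,4S,5Z)-3-{[(4R)-4-benzyl-2-oxo-1,3-oxazolidin-3-yl]carbonyl}-4-hydroxy-6-methyloct-5-en-7-ynoate | COC(=O)C[C@H](C(=O)N1[C@H](Cc2ccccc2)COC1=O)[C@@H](O)/C=C(/C)C#C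
F8 | step 4 | (4R)-4-benzyl-3-{[(2S,3S)-2-[(1Z)-2-methylbut-1-en-3-yn-1-yl]-5-oxooxolan-3-yl]carbonyl}-1,3-oxazolidin-2-one | C1C(=O)O[C@@H](/C=C(/C)C#C)[C@H]1C(=O)N2[C@H](Cc3ccccc3)COC2=O
F9 | step 9 | isobutyl carbonic anhydride of 10 | C1C(=O)O[C@@H](/C=C(/C)C=C)[C@H]1C(=O)OC(=O)OCC(C)C
F10 | step 9 | (4R,5S)-4-(hydroxymethyl)-5-[(1Z)-2-methylbuta-1,3-dien-1-yl]oxolan-2-one | C1C(=O)O[C@@H](/C=C(/C)C=C)[C@H]1CO
F11 | step 9 | (2S,3S)-2-[(1Z)-2-methylbuta-1,3-dien-1-yl]-5-oxooxolane-3-carbaldehyde | C1C(=O)O[C@@H](/C=C(/C)C=C)[C@H]1C=O
F12 | step 21 | 8-O-{2-[bis(2,2,2-trifluoroethoxy)phosphoryl]propanoyl} derivative of 31 | C=C1C(=O)O[C@H]2/C=C(/C)[C@@H]3C[C@@H](OC(C)(C)O3)C(=C)C[C@@H](OC(=O)C(C)P(=O)(OCC(F)(F)F)OCC(F)(F)F)[C@@H]12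
A1 | alternative 1 | ten-membered 1-hydroxy-10-oxo carbocycle with 4Z olefin, 3-O-TBS, 6-O- and 8-O-(4-methoxybenzyl) and 7-(1,3-dioxolan-2-ylmethyl) groups | COc1ccc(cc1)CO[C@H]2/C=C(/C)[C@@H](O[Si](C)(C)C(C)(C)C)C[C@@H](O)C(=O)C[C@@H](OCc3ccc(OC)cc3)[C@H]2CC4OCCO4
A2 | alternative 2 | tricyclic photoadduct: γ-lactone and cyclobutane fused at C6–C7 and C6–C9 to the eight-membered C10 ketone, 1-O-TBS, 3-O-TBS, 8-O-triethylsilyl | C1[C@H](O[Si](C)(C)C(C)(C)C)/C(C)=C\[C@@]23OC(=O)C[C@@H]2[C@H](O[Si](CC)(CC)CC)[C@H]3C(=O)[C@@H]1O[Si](C)(C)C(C)(C)C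
A3 | alternative 3 | 3-O-acetyl-1-O-TBS derivative of the target | C=C1C(=O)O[C@H]2/C=C(/C)[C@@H](OC(C)=O)C[C@@H](O[Si](C)(C)C(C)(C)C)C(=C)C[C@@H](OC(=O)/C(C)=C\C)[C@@H]12
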